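**Plan**
- The retrosynthesis first removes the 7-O-benzyl group of unit 1 (the 8-aryloxyacacetin half). It then opens ring C of unit 2 (the 5-hydroxy-7-methoxyflavone half) at C4a–C4, C3–C4 and O1–C2, giving 2-iodo-5-methoxybenzene-1,3-diol, CO and a terminal aryl alkyne carried on O8 of unit 1.
- Enabling feature: in ring A of unit 2, C4a is flanked by C5–OH and C8a–O1, with the 7-OMe para to it. In the iodoresorcinol these two oxygens are symmetry-equivalent, so the annulation can give only one flavone.
- Further cuts: the alkyne to an aldehyde (one-carbon homologation), the diaryl ether C8(unit 1)–O–C4'(unit 2) to the 8-phenol of unit 1 plus 4-fluorobenzaldehyde, and the 8-OH to the C8–H of 7-O-benzylacacetin.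
- Forward: rings A, B and C of unit 1 come intact from acacetin and are functionalised in four steps. The iodoresorcinol is made in three steps. Ring C of unit 2 is the only ring built (step 8), and hydrogenolysis finishes the synthesis.
- The target has no stereocentre and no configured double bond, so no stereochemistry has to be set.

Key step: step 8

Remark: the enaminone that passes through step 8 is drawn as its E isomer; its push–pull C=C bond rotates easily and its geometry has no bearing on the outcome. Acacetin, 5-methoxyresorcinol, 4-fluorobenzaldehyde and carbon monoxide are taken as commercial.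

**Route**

Step 1
Reactants: 1 acacetin (5,7-dihydroxy-2-(4-methoxyphenyl)-4H-chromen-4-one)
Product: 2 7-(benzyloxy)-5-hydroxy-2-(4-methoxyphenyl)-4H-chromen-4-one
Conditions: BnBr (1.1 equiv), K2CO3 (1.2 equiv), acetone, reflux
Reagents that add atoms: benzyl bromide, BrCc1ccccc1
Why: Williamson etherification, in which the 7-OH (the most acidic phenol, para to the C4 carbonyl) is alkylated while the 5-OH stays locked in its hydrogen bond to that carbonyl, so one equivalent of benzyl bromide should react at O7 only.

Step 2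
Reactants: 2 7-(benzyloxy)-5-hydroxy-2-(4-methoxyphenyl)-4H-chromen-4-one
Product: 4 7-(benzyloxy)-5,8-dihydroxy-2-(4-methoxyphenyl)-4H-chromen-4-one, via potassium 8-sulfate 3 (not isolated)
Conditions: K2S2O8, aq. KOH, pyridine, 0 °C to rt; acidify and filter off unchanged 2; then aq. HCl, Na2SO3, 80 °C, under argon
Reagents that add atoms: potassium peroxodisulfate, [K+].[K+].[O-]S(=O)(=O)OOS(=O)(=O)[O-]
Why: Elbs persulfate oxidation, in which the 5-phenoxide attacks a peroxide oxygen of peroxodisulfate through its para carbon C8 to give the aryl sulfate, whose S–O bond is then hydrolysed by warm dilute acid that should leave the benzyl ether and the pyranone untouched.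

Step 3
Reactants: 4 7-(benzyloxy)-5,8-dihydroxy-2-(4-methoxyphenyl)-4H-chromen-4-one; 5 4-fluorobenzaldehyde
Product: 6 4-{[7-(benzyloxy)-5-hydroxy-2-(4-methoxyphenyl)-4-oxo-4H-chromen-8-yl]oxy}benzaldehyde
Conditions: K2CO3 (2 equiv), 5 (1.1 equiv), degassed DMF, 90 °C, argon
Reagents that add atoms: none
Why: Nucleophilic aromatic substitution (SNAr), in which the free 8-phenoxide, far more nucleophilic than the chelated 5-OH, displaces fluoride para to the formyl group through a Meisenheimer intermediate, with exclusion of air keeping the hydroquinone from oxidising to the 5,8-quinone.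

Step 4
Reactants: 6 4-{[7-(benzyloxy)-5-hydroxy-2-(4-methoxyphenyl)-4-oxo-4H-chromen-8-yl]oxy}benzaldehyde
Product: 7 7-(benzyloxy)-8-(4-ethynylphenoxy)-5-hydroxy-2-(4-methoxyphenyl)-4H-chromen-4-one
Conditions: dimethyl (1-diazo-2-oxopropyl)phosphonate (1.5 equiv), K2CO3 (3 equiv), MeOH–THF, 0 °C to rt
Reagents that add atoms: dimethyl (1-diazo-2-oxopropyl)phosphonate, COP(=O)(OC)C(=[N+]=[N-])C(C)=O
Why: Seyferth–Gilbert homologation in the Ohira–Bestmann variant, in which methanolysis of the acetyl group releases the diazomethylphosphonate anion that converts the non-enolisable aryl aldehyde into the terminal alkyne under conditions mild enough for the flavone, the benzyl ether and the free 5-OH.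

Step 5
Reactants: 8 5-methoxyresorcinol (5-methoxybenzene-1,3-diol)
Product: 9 1-methoxy-3,5-bis(methoxymethoxy)benzene
Conditions: NaH (2.4 equiv), MOMCl (2.4 equiv), DMF, 0 °C to rt
Reagents that add atoms: chloromethyl methyl ether, COCCl
Why: Double Williamson-type O-alkylation of the bis-phenoxide installs two methoxymethyl acetals that serve both as protecting groups and as strong directors for ortho-lithiation.

Step 6
Reactants: 9 1-methoxy-3,5-bis(methoxymethoxy)benzene
Product: 11 2-iodo-5-methoxy-1,3-bis(methoxymethoxy)benzene, via aryllithium 10 (not isolated)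
Conditions: n-BuLi (1.1 equiv), THF, 0 °C; then I2, THF, −78 °C to rt
Reagents that add atoms: iodine, II
Why: Directed ortho-metalation, in which n-BuLi removes the ring hydrogen flanked by both OMOM groups (two chelating acetal oxygens cooperate and should outcompete the sites between OMOM and OMe) and iodine then quenches the aryllithium at that carbon.

Step 7
Reactants: 11 2-iodo-5-methoxy-1,3-bis(methoxymethoxy)benzene
Product: 12 2-iodo-5-methoxybenzene-1,3-diol
Conditions: aq. HCl (2 M), MeOH, 40 °C, dark
Reagents that add atoms: none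
Why: Acid-catalysed acetal exchange with methanol frees both phenols as dimethoxymethane forms, and the low temperature and exclusion of light should limit protodeiodination of the electron-rich ring.

Step 8
Reactants: 12 2-iodo-5-methoxybenzene-1,3-diol (1.3 equiv); 13 carbon monoxide; 7 7-(benzyloxy)-8-(4-ethynylphenoxy)-5-hydroxy-2-(4-methoxyphenyl)-4H-chromen-4-one
Product: 16 7-(benzyloxy)-5-hydroxy-8-[4-(5-hydroxy-7-methoxy-4-oxo-4H-chromen-2-yl)phenoxy]-2-(4-methoxyphenyl)-4H-chromen-4-one, via ynone 14 (not isolated), via enaminone 15 (not isolated)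
Conditions: PdCl2(PPh3)2 (5 mol %), CO (10 bar), Et2NH, DMF, 90 °C, no copper salt
Reagents that add atoms: none
Why: Zerovalent palladium, formed in situ from PdCl2(PPh3)2, inserts into the C–I bond of 12, CO insertion gives an aroyl complex of divalent palladium, and the diethylamine-deprotonated alkyne 7 is transferred to it without copper, so that reductive elimination forges C4a–C4 and C3–C4 in ynone 14. The closest known reaction type is the carbonylative Sonogashira annulation of 2-iodophenols with terminal aryl alkynes to flavones in a secondary amine. Diethylamine then adds to the ynone in conjugate fashion to give enaminone 15, and a flanking phenol attacks the amine-bearing carbon and expels diethylamine, which forms O1–C2 and closes ring C of unit 2 in what is overall a 6-endo-dig closure (an addition–elimination at the enaminone β-carbon). No stereocentre is created. The step needs carbonylation to precede alkynylation, which CO pressure, the absence of copper and the ready migration of the electron-rich aryl group onto CO should secure against direct coupling and furan formation, and it needs 6-endo rather than 5-exo (aurone) closure, which the enaminone enforces because its only electrophilic carbon is the β-carbon. No regiochemical choice exists, since the two hydroxyls flanking the iodine of 12 are related by symmetry: whichever closes, the other ends as the hydrogen-bonded 5-OH and the methoxyl para to iodine as the 7-OMe.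

Step 9
Reactants: 16 7-(benzyloxy)-5-hydroxy-8-[4-(5-hydroxy-7-methoxy-4-oxo-4H-chromen-2-yl)phenoxy]-2-(4-methoxyphenyl)-4H-chromen-4-one
Product: 17 5,7-dihydroxy-8-[4-(5-hydroxy-7-methoxy-4-oxo-4H-chromen-2-yl)phenoxy]-2-(4-methoxyphenyl)-4H-chromen-4-one (CNP0124888.0)
Conditions: H2 (1 atm), 10% Pd/C, THF–MeOH, rt
Reagents that add atoms: none
Why: Hydrogenolysis of the benzylic C–O bond on Pd/C frees the 7-OH of unit 1, while the C2=C3 bonds of both 4-pyranones, the diaryl ether and the methyl ethers should not react under these mild conditions.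

**Compound list**

1 | acacetin, 5,7-dihydroxy-2-(4-methoxyphenyl)-4H-chromen-4-one | COc1ccc(-c2cc(=O)c3c(O)cc(O)cc3o2)cc1 | starting material
2 | 7-(benzyloxy)-5-hydroxy-2-(4-methoxyphenyl)-4H-chromen-4-one | COc1ccc(-c2cc(=O)c3c(O)cc(OCc4ccccc4)cc3o2)cc1 | intermediate
3 | potassium 7-(benzyloxy)-5-hydroxy-2-(4-methoxyphenyl)-4-oxo-4H-chromen-8-yl sulfate | COc1ccc(-c2cc(=O)c3c(O)cc(OCc4ccccc4)c(OS(=O)(=O)[O-])c3o2)cc1.[K+] | intermediate
4 | 7-(benzyloxy)-5,8-dihydroxy-2-(4-methoxyphenyl)-4H-chromen-4-one | COc1ccc(-c2cc(=O)c3c(O)cc(OCc4ccccc4)c(O)c3o2)cc1 | intermediate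
5 | 4-fluorobenzaldehyde | O=Cc1ccc(F)cc1 | starting material
6 | 4-{[7-(benzyloxy)-5-hydroxy-2-(4-methoxyphenyl)-4-oxo-4H-chromen-8-yl]oxy}benzaldehyde | COc1ccc(-c2cc(=O)c3c(O)cc(OCc4ccccc4)c(Oc4ccc(C=O)cc4)c3o2)cc1 | intermediate
7 | 7-(benzyloxy)-8-(4-ethynylphenoxy)-5-hydroxy-2-(4-methoxyphenyl)-4H-chromen-4-one | COc1ccc(-c2cc(=O)c3c(O)cc(OCc4ccccc4)c(Oc4ccc(C#C)cc4)c3o2)cc1 | intermediate
8 | 5-methoxyresorcinol, 5-methoxybenzene-1,3-diol | COc1cc(O)cc(O)c1 | starting material
9 | 1-methoxy-3,5-bis(methoxymethoxy)benzene | COCOc1cc(OC)cc(OCOC)c1 | intermediate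
10 | [4-methoxy-2,6-bis(methoxymethoxy)phenyl]lithium | [Li]c1c(OCOC)cc(OC)cc1OCOC | intermediate
11 | 2-iodo-5-methoxy-1,3-bis(methoxymethoxy)benzene | COCOc1cc(OC)cc(OCOC)c1I | intermediate
12 | 2-iodo-5-methoxybenzene-1,3-diol | COc1cc(O)c(I)c(O)c1 | intermediate
13 | carbon monoxide | [C-]#[O+] | starting material
14 | 7-(benzyloxy)-8-{4-[3-(2,6-dihydroxy-4-methoxyphenyl)-3-oxoprop-1-yn-1-yl]phenoxy}-5-hydroxy-2-(4-methoxyphenyl)-4H-chromen-4-one | COc1cc(O)c(C(=O)C#Cc2ccc(Oc3c(OCc4ccccc4)cc(O)c4c(=O)cc(-c5ccc(OC)cc5)oc34)cc2)c(O)c1 | intermediate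
15 | 7-(benzyloxy)-8-{4-[(1E)-1-(diethylamino)-3-(2,6-dihydroxy-4-methoxyphenyl)-3-oxoprop-1-en-1-yl]phenoxy}-5-hydroxy-2-(4-methoxyphenyl)-4H-chromen-4-one | CCN(CC)/C(c1ccc(Oc2c(OCc3ccccc3)cc(O)c3c(=O)cc(-c4ccc(OC)cc4)oc23)cc1)=C/C(=O)c1c(O)cc(OC)cc1O | intermediate
16 | 7-(benzyloxy)-5-hydroxy-8-[4-(5-hydroxy-7-methoxy-4-oxo-4H-chromen-2-yl)phenoxy]-2-(4-methoxyphenyl)-4H-chromen-4-one | COc1cc(O)c2c(c1)oc(-c1ccc(Oc3c(OCc4ccccc4)cc(O)c4c(=O)cc(-c5ccc(OC)cc5)oc34)cc1)cc2=O | intermediate
17 | 5,7-dihydroxy-8-[4-(5-hydroxy-7-methoxy-4-oxo-4H-chromen-2-yl)phenoxy]-2-(4-methoxyphenyl)-4H-chromen-4-one (CNP0124888.0) | COc1ccc(-c2cc(=O)c3c(O)cc(O)c(Oc4ccc(-c5cc(=O)c6c(O)cc(OC)cc6o5)cc4)c3o2)cc1 | target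

**Step count and risks**

Total step count: 9. Longest linear sequence: 6 steps (steps 1, 2, 3, 4, 8, 9 from acacetin); the iodoresorcinol branch contributes steps 5–7.

Steps most likely to fail:

1. Step 8. The arylpalladium intermediate may be alkynylated before it takes up CO, which leads on to furan annulation. The aroylpalladium species may also be intercepted by diethylamine, or the electron-rich ring may lose iodine reductively before oxidative addition becomes productive. The fallback builds ring C of unit 2 by chalcone chemistry, setting out from aldehyde 6 and returning at 16. Commercial 2',6'-dihydroxy-4'-methoxyacetophenone is mono-protected (MOMCl, i-Pr2NEt, CH2Cl2) to 1-[2-hydroxy-4-methoxy-6-(methoxymethoxy)phenyl]ethan-1-one F1. Claisen–Schmidt condensation of F1 with 6 (KOH, EtOH–THF, rt) should give the (E)-chalcone F2. Oxidative cyclisation with catalytic I2 in DMSO at 120 °C should close the pyranone to the 5-O-methoxymethyl flavone F3. Brief treatment with HCl in MeOH removes any surviving acetal and delivers 16.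

2. Step 2. Conversion of the chelated, electron-poor phenoxide by peroxodisulfate may stay low, with oxidative degradation of the phenoxide competing with sulfate formation, so that throughput is insufficient. The fallback introduces the C8 oxygen by cross-coupling, setting out from acacetin 1 and returning at 6; it also bypasses steps 1 and 3. Exhaustive benzylation (excess BnBr, K2CO3, DMF, 80 °C) gives 5,7-bis(benzyloxy)-2-(4-methoxyphenyl)-4H-chromen-4-one F4. Electrophilic iodination (N-iodosuccinimide, catalytic CF3CO2H, MeCN) should go to C8 once the 5-oxygen is alkylated, giving the 8-iodide F5. Ullmann-type C–O coupling with 4-hydroxybenzaldehyde (CuI, picolinic acid, K3PO4, DMSO, 90 °C) gives 4-{[5,7-bis(benzyloxy)-2-(4-methoxyphenyl)-4-oxo-4H-chromen-8-yl]oxy}benzaldehyde F6. Chelation-controlled cleavage of the benzyl ether peri to the carbonyl with MgBr2·OEt2 (toluene–ether, reflux) then gives 6.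

3. Step 3. The 5,8-hydroquinone may be oxidised to the quinone in hot basic DMF, and substitution by a phenoxide flanked on both sides may be sluggish, allowing decomposition to overtake ether formation. The fallback replaces SNAr by metal-free aryl transfer from a diaryliodonium salt at room temperature, setting out from 4 and returning at 6. (4-Formylphenyl)(2,4,6-trimethoxyphenyl)iodonium 4-methylbenzenesulfonate F7 is prepared in one pot from 4-iodobenzaldehyde (mCPBA, TsOH, then 1,3,5-trimethoxybenzene). Reaction of 4 with F7 and K2CO3 in MeCN at rt under argon should transfer the electron-poor formylphenyl group to O8 and give 6 directly.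

Further compounds
F1 | step 8 | 1-[2-hydroxy-4-methoxy-6-(methoxymethoxy)phenyl]ethan-1-one | CC(=O)c1c(O)cc(OC)cc1OCOC
F2 | step 8 | (E)-3-(4-{[7-(benzyloxy)-5-hydroxy-2-(4-methoxyphenyl)-4-oxo-4H-chromen-8-yl]oxy}phenyl)-1-[2-hydroxy-4-methoxy-6-(methoxymethoxy)phenyl]prop-2-en-1-one | COCOc1cc(OC)cc(O)c1C(=O)/C=C/c1ccc(Oc2c(OCc3ccccc3)cc(O)c3c(=O)cc(-c4ccc(OC)cc4)oc23)cc1
F3 | step 8 | 7-(benzyloxy)-5-hydroxy-8-{4-[7-methoxy-5-(methoxymethoxy)-4-oxo-4H-chromen-2-yl]phenoxy}-2-(4-methoxyphenyl)-4H-chromen-4-one | COCOc1cc(OC)cc2oc(-c3ccc(Oc4c(OCc5ccccc5)cc(O)c5c(=O)cc(-c6ccc(OC)cc6)oc45)cc3)cc(=O)c12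
F4 | step 2 | 5,7-bis(benzyloxy)-2-(4-methoxyphenyl)-4H-chromen-4-one | COc1ccc(-c2cc(=O)c3c(OCc4ccccc4)cc(OCc4ccccc4)cc3o2)cc1
F5 | step 2 | 5,7-bis(benzyloxy)-8-iodo-2-(4-methoxyphenyl)-4H-chromen-4-one | COc1ccc(-c2cc(=O)c3c(OCc4ccccc4)cc(OCc4ccccc4)c(I)c3o2)cc1
F6 | step 2 | 4-{[5,7-bis(benzyloxy)-2-(4-methoxyphenyl)-4-oxo-4H-chromen-8-yl]oxy}benzaldehyde | COc1ccc(-c2cc(=O)c3c(OCc4ccccc4)cc(OCc4ccccc4)c(Oc4ccc(C=O)cc4)c3o2)cc1
F7 | step 3 | (4-formylphenyl)(2,4,6-trimethoxyphenyl)iodonium 4-methylbenzenesulfonate | COc1cc(OC)c([I+]c2ccc(C=O)cc2)c(OC)c1.Cc1ccc(S(=O)(=O)[O-])cc1
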